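How steeply does the rate of making left-handed product at 10 % conversion depend on the catalyst charged, when every run so far used 5 mM?

common to all: added ligand 2.7 mM
- birch: left-handed substrate 0.025 M; right-handed substrate 0.025 M; reagent 0.060 M; catalyst 5 mM; run made earlier
- alder: left-handed substrate 0.038 M; right-handed substrate 0.038 M; reagent 0.060 M; catalyst 5 mM; run made earlier
- maple: left-handed substrate 0.050 M; right-handed substrate 0.050 M; reagent 0.090 M; catalyst 5 mM; run made earlier
- flask: left-handed substrate 0.050 M; right-handed substrate 0.050 M; reagent 0.0600 M; catalyst 5.0 mM

- birch (time / s: left-handed product / %, left-handed substrate / %): 12.0: 3.5, 48.2; 25.0: 5.9, 44.7; 40.0: 5.2, 42.7; 50.0: 7.8, 42.5; 60.0: 9.8, 41.0; 80.0: 9.6, 40.6; 90.0: 10.0, 39.6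
- alder (time / s: left-handed product / %, left-handed substrate / %): 10.0: 4.8, 48.5; 12.0: 0, 46.6; 15.0: 3.6, 48.4; 25.0: 7.4, 43.5; 40.0: 7.0, 43.0; 60.0: 9.8, 41.9; 90.0: 11.7, 39.9
- maple (time / s: left-handed product / %, left-handed substrate / %): 10.0: 4.9, 47.3; 25.0: 7.5, 42.8; 40.0: 9.6, 41.8; 60.0: 9.4, 41.0; 90.0: 12.7, 37.6

(readings scatter by 1 percentage point)

- catalyst is single-handed; left-handed substrate and right-handed substrate are mirror images of each other, charged as a racemate, each of them at the stated concentration
- no earlier run changes the charge of catalyst; that part of a forecast is a guess

- apparent order in catalyst when 10 % of the left-handed substrate and right-handed substrate together are converted (percent change of the rate of making left-handed product for one percent more catalyst charged)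

I bracketed it. From below: if the fall in rate went with turnover, the curves would depend on catalyst times time, the mark would be met in the same state, and the order would be 1.

From above: in maple the left-handed product stood at 4.9 % after 10.0 s but at 12.7 % after 90.0 s, with left-handed substrate still at 37.6 % of both substrates charged. Suppose that this slowing runs on a clock the catalyst does not touch: more catalyst then reaches the mark earlier, on a steeper part of the curve. A curve climbing as time to the power n has a rate n times its mean rate so far. One percent more catalyst then brings the mark forward by one over n percent, and the rate gains one over n percent in total, partly from the catalyst and partly from being earlier.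

Read between 25.0 s and 90.0 s, with the product readings of the earlier runs summed, the upper end came to 2.55: this is the lateness ratio, the mean rate up to the mark divided by the rate at the mark. Birch alone gave 2.43 and alder alone 2.80. These are readings with their scatter, so the upper end is an estimate and not a strict bound; I took the summed value as my reckoning.

The forecast guessed about 2, inside my bracket but lower than my reckoning, on the ground “Deactivation independent of catalyst charge gives about 2–4, because more catalyst reaches 10% earlier, while it is still fresher.”

The flask gave 2.7, above the lateness ratio of 2.55.

    reagent + catalyst + left-handed substrate → catalyst + left-handed product (k = 23.8 /M²/s)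
    reagent + catalyst + right-handed substrate → catalyst + right-handed product (k = 1.15 /M²/s)
    catalyst + added ligand ⇌ idle complex (K = 200 /M, k = 3.09 /M/s)
    2 reagent → self-condensation product (k = 0.274 /M/s)

In the flask at 0.285 min, self-condensation, a step with no catalyst in it, used reagent 4.0 times as fast as the making of left-handed product did. By 1.25 min the reagent in the flask stood at 23.0 % of its charge, with left-handed product at 9.56 % of both substrates charged.

The numbers in the tables are simulated on assumed constants.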